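**Plan**
- Retrosynthetic cuts: the lactone carbonyl C12 (O6–C12 and C11–C12, i.e. carbon monoxide onto a C7 ethynyl group and the C6 hydroxyl), the O–C5 ester bond (epoxide opening), the C2–C3 bond of the ketol chain (sulfone acylation), and finally the ring bonds C1–C10 and C6–C7.
- Enabling feature: in the seven-membered carbocycle the acyl-bearing C1 and the oxygenated C9 flank C10, so the ring is a masked cyclohepta-1,4-diene (C1=C5, C8=C9) whose three sp3 carbons C6, C7 and C10 carry their substituents on one face, which is what a cis-divinylcyclopropane Cope shift delivers.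
- Forward order: a siloxy vinyldiazoacetate and a silyloxy dienyne are joined; the cyclopropane forms and expands in the same operation to the seven-membered ring; an epoxide across C1/C5 is then made and opened; the α-methylene-γ-butyrolactone is closed last.
- Stereochemistry: C6, C7 and C10 from the key step (chiral dirhodium catalyst plus alkene geometries); C9 by hindered-hydride reduction and Mitsunobu inversion; C1 and C5 by hydroxyl-directed epoxidation and SN2 opening; C4 from (S)-propylene oxide; the ester centre from (R)-2-methylbutanoic acid.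

Key step: step 5

Numbering and abbreviations: ring carbons in order are C1 (carries the ketol chain C2–C4), C5, C6, C7, C8, C9, C10 (carries the methyl); lactone carbons are C11 (on C7), C12 (carbonyl) and C13 (methylene). α is the ring face bearing the C10 methyl, β the other face. TBS = tert-butyldimethylsilyl, TES = triethylsilyl, TIPS = triisopropylsilyl, TBDPS = tert-butyldiphenylsilyl.

Assumption: Rh2(R-DOSP)4 is taken to select the face of the Z silyl enol ether in the sense it shows with styrene (donor cis to the alkene π-substituent, here the (1S,2R) cyclopropane); Rh2(S-DOSP)4 would replace it if this sense proved reversed.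

**Route**

Step 1
Reactants: 1 ethyl diazoacetate; 2 (tert-butyldimethylsilyloxy)acetaldehyde
Product: 3 ethyl 2-diazo-3-hydroxy-4-(TBS-oxy)butanoate (racemic)
Conditions: DBU (10 mol %), MeCN, rt
Reagents that add atoms: none
Why: Base-catalysed aldol-type addition of the acidic diazo C–H carbon to the aldehyde; the new carbinol centre is removed in the next step, so its configuration does not matter.

Step 2
Reactants: 3 ethyl 2-diazo-3-hydroxy-4-(TBS-oxy)butanoate
Product: 4 ethyl (E)-2-diazo-4-(TBS-oxy)but-3-enoate (fragment 1; used freshly prepared)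
Conditions: POCl3, Et3N, CH2Cl2, 0 °C → rt
Reagents that add atoms: none
Why: Dehydration of a β-hydroxy-α-diazo ester through its dichlorophosphate, where only C4 carries β-hydrogens and the conjugated E enol ether is the less strained geometry.

Step 3
Reactants: 5 diethyl (2-oxobutyl)phosphonate; 6 3-(triisopropylsilyl)prop-2-ynal
Product: 7 (E)-7-(triisopropylsilyl)hept-4-en-6-yn-3-one
Conditions: LiCl, iPr2NEt, MeCN, 0 °C → rt
Reagents that add atoms: none
Why: Horner–Wadsworth–Emmons olefination with a stabilised β-ketophosphonate under mild amine/LiCl conditions, which should give the E enone without base damage to the ynal.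

Step 4
Reactants: 7 (E)-7-(triisopropylsilyl)hept-4-en-6-yn-3-one
Product: 8 (2Z,4E)-3-(triethylsilyloxy)-7-(triisopropylsilyl)hepta-2,4-dien-6-yne (fragment 2)
Conditions: Et3SiOTf, Et3N, CH2Cl2, −78 → 0 °C
Reagents that add atoms: triethylsilyl trifluoromethanesulfonate, CC[Si](CC)(CC)OS(=O)(=O)C(F)(F)F
Why: Soft enolisation and O-silylation of an ethyl ketone, which can enolise only toward the ethyl group and should favour the Z enol ether (methyl cis to oxygen) to minimise allylic strain.

Step 5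
Reactants: 4 ethyl (E)-2-diazo-4-(TBS-oxy)but-3-enoate; 8 (2Z,4E)-3-(triethylsilyloxy)-7-(triisopropylsilyl)hepta-2,4-dien-6-yne
Product: 10 ethyl (6S,7S,10R)-6α-(TBS-oxy)-10α-methyl-9-(TES-oxy)-7α-[(TIPS)ethynyl]cyclohepta-1(5),8-diene-1-carboxylate, via cis-divinylcyclopropane 9 (not isolated)
Conditions: Rh2(R-DOSP)4 (dirhodium tetrakis[(R)-N-(4-dodecylphenylsulfonyl)prolinate], 1 mol %), hexanes, −40 °C → rt, slow addition of 4; then 40 °C
Reagents that add atoms: none
Why: The dirhodium carboxylate converts 4 into a donor/acceptor vinylcarbenoid whose carbenoid carbon (C1) adds [2+1] across the electron-rich C9=C10 enol ether bond of 8, closing the three-membered ring C1–C9–C10 by asynchronous carbene transfer in which C10 bonds first and charge builds at the oxygen-stabilised C9; the E-disubstituted enyne alkene and the shielded silylalkyne are not attacked by this class of carbenoid, which secures site selectivity. The cis-divinylcyclopropane 9 then undergoes a strain-driven [3,3] sigmatropic (Cope) shift through a boat transition state that breaks C1–C9 and forms C6–C7, so the seven-membered ring is closed by sigmatropic ring expansion (overall bonds C1–C10 and C6–C7, a formal [4+3] cycloaddition). The closest known reaction type is the dirhodium-catalysed tandem cyclopropanation/Cope rearrangement of vinyldiazoacetates with dienes, 2-silyloxydienes included. C10 is set by the chiral catalyst, which chooses the face of the enol ether, while the Z geometry keeps the methyl cis to the silyloxy group and therefore anti to both vinyl groups. C6 and C7 are set by the E geometries of the enol ether in 4 and of the enyne in 8, which both point outward in the boat and so end cis to each other and to the C10 methyl. The cis-divinyl arrangement relies on the usual preference of such carbenoids to place the vinyl donor cis to the unsaturated substituent of the alkene, and the substituent at the vinyl terminus of 4 should suppress vinylogous attack.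

Step 6
Reactants: 10 cycloheptadiene from step 5
Product: 11 ethyl 6α-(TBS-oxy)-10α-methyl-9-oxo-7α-[(TIPS)ethynyl]cyclohept-1(5)-ene-1-carboxylate
Conditions: AcOH/THF/H2O (3:6:1), 0 °C
Reagents that add atoms: none
Why: Mild acid hydrolysis of a silyl enol ether, far faster than cleavage of the secondary TBS ether; protonation occurs at C8, so no stereocentre is touched and the weakly acidic medium avoids enolisation toward C10.

Step 7
Reactants: 11 C9 ketone
Product: 12 ethyl 6α-(TBS-oxy)-9α-hydroxy-10α-methyl-7α-[(TIPS)ethynyl]cyclohept-1(5)-ene-1-carboxylate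
Conditions: LiBH(sBu)3, THF, −78 °C
Reagents that add atoms: none
Why: Steric-approach-controlled ketone reduction in which the bulky hydride attacks the β face, away from the α-oriented C10 methyl, C7 alkynyl and C6 silyloxy groups, to give the 9α alcohol; it should outpace conjugate reduction of the hindered enoate at this temperature.

Step 8
Reactants: 12 9α-alcohol
Product: 13 ethyl 6α-(TBS-oxy)-10α-methyl-9β-(4-nitrobenzoyloxy)-7α-[(TIPS)ethynyl]cyclohept-1(5)-ene-1-carboxylate
Conditions: 4-O2NC6H4CO2H, PPh3, DIAD, toluene, 0 °C → rt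
Reagents that add atoms: 4-nitrobenzoic acid, O=C(O)c1ccc([N+](=O)[O-])cc1
Why: Mitsunobu reaction with an acidic carboxylic acid, in which SN2 displacement of the oxyphosphonium from the open β face inverts C9 to the configuration of the target.

Step 9
Reactants: 13 9β-(4-nitrobenzoate)
Product: 14 ethyl 6α-(TBS-oxy)-9β-hydroxy-10α-methyl-7α-[(TIPS)ethynyl]cyclohept-1(5)-ene-1-carboxylate
Conditions: K2CO3, EtOH, rt
Reagents that add atoms: none
Why: Base-catalysed transesterification of the activated aryl ester, run in ethanol so that the ring ethyl ester cannot be scrambled.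

Step 10
Reactants: 14 9β-alcohol
Product: 15 ethyl 6α-(TBS-oxy)-10α-methyl-9β-(TIPS-oxy)-7α-[(TIPS)ethynyl]cyclohept-1(5)-ene-1-carboxylate
Conditions: iPr3SiOTf, 2,6-lutidine, CH2Cl2, 0 °C
Reagents that add atoms: triisopropylsilyl trifluoromethanesulfonate, CC(C)[Si](OS(=O)(=O)C(F)(F)F)(C(C)C)C(C)C
Why: Silylation of a hindered secondary alcohol with a silyl triflate, giving an ether that later survives the selective removal of the C6 TBS group.

Step 11
Reactants: 16 (S)-propylene oxide
Product: 17 (S)-1-(phenylsulfonyl)propan-2-ol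
Conditions: PhSO2Na, AcOH, EtOH/H2O, 60 °C (sealed vessel)
Reagents that add atoms: sodium benzenesulfinate, O=S([O-])c1ccccc1.[Na+]
Why: SN2 opening of the epoxide at its unsubstituted carbon by the sulfur of the sulfinate, which leaves the stereocentre untouched.

Step 12
Reactants: 17 (S)-1-(phenylsulfonyl)propan-2-ol
Product: 18 (S)-2-(TBDPS-oxy)propyl phenyl sulfone (fragment 3)
Conditions: tBuPh2SiCl, imidazole, DMF, rt
Reagents that add atoms: tert-butyl(chloro)diphenylsilane, CC(C)(C)[Si](Cl)(c1ccccc1)c1ccccc1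
Why: Standard imidazole-promoted silylation of a secondary alcohol, chosen because this ether resists the later HF·pyridine step.

Step 13
Reactants: 15 ring ethyl ester
Product: 19 N-methoxy-N-methyl-6α-(TBS-oxy)-10α-methyl-9β-(TIPS-oxy)-7α-[(TIPS)ethynyl]cyclohept-1(5)-ene-1-carboxamide
Conditions: MeNHOMe·HCl, iPrMgCl, THF, −20 → 0 °C
Reagents that add atoms: N,O-dimethylhydroxylamine hydrochloride, CNOC.Cl
Why: Weinreb amide formation by aminolysis of the ester with the chloromagnesium amide, which prepares a clean single acylation in the next step.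

Step 14
Reactants: 19 Weinreb amide; 18 (S)-2-(TBDPS-oxy)propyl phenyl sulfone
Product: 21 1-[(3S)-3-(TBDPS-oxy)-2-(phenylsulfonyl)butanoyl]-6α-(TBS-oxy)-10α-methyl-9β-(TIPS-oxy)-7α-[(TIPS)ethynyl]cyclohept-1(5)-ene (C3 epimers), via lithiated sulfone 20 (not isolated)
Conditions: 18 (2 equiv), n-BuLi, THF, −78 °C; then 19, −78 → −40 °C
Reagents that add atoms: none
Why: Acylation of an α-sulfonyl carbanion by a Weinreb amide, where the chelated tetrahedral intermediate prevents over-addition, the low temperature restrains β-elimination of the silyloxy group, and the C3 epimers converge in the next step.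

Step 15
Reactants: 21 β-keto sulfone
Product: 22 1-[(S)-3-(TBDPS-oxy)butanoyl]-6α-(TBS-oxy)-10α-methyl-9β-(TIPS-oxy)-7α-[(TIPS)ethynyl]cyclohept-1(5)-ene
Conditions: SmI2 (2.2 equiv), THF/MeOH, −78 °C
Reagents that add atoms: none
Why: Reductive desulfonylation of a β-keto sulfone by single-electron transfer from samarium diiodide, which at this temperature should be much faster than reduction of the cross-conjugated enone.

Step 16
Reactants: 22 silyl-protected enone
Product: 23 1-[(S)-3-(TBDPS-oxy)butanoyl]-6α-hydroxy-10α-methyl-9β-(TIPS-oxy)-7α-[(TIPS)ethynyl]cyclohept-1(5)-ene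
Conditions: HF·pyridine, pyridine, THF, 0 °C
Reagents that add atoms: none
Why: Selective desilylation, in which the secondary TBS ether is cleaved by buffered HF well before the bulkier TIPS and TBDPS ethers, and the carbon-bound TIPS group is inert.

Step 17
Reactants: 23 γ-hydroxy enone
Product: 24 1α,5α-epoxy-1β-[(S)-3-(TBDPS-oxy)butanoyl]-6α-hydroxy-10α-methyl-9β-(TIPS-oxy)-7α-[(TIPS)ethynyl]cycloheptane
Conditions: tBuOOH, n-BuLi, THF, −78 → −20 °C
Reagents that add atoms: tert-butyl hydroperoxide, CC(C)(C)OO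
Why: Alkoxide-directed nucleophilic (Weitz–Scheffer) epoxidation, in which the lithium alkoxide at C6 delivers the peroxide to C5 on the α face and the enolate closes the oxirane on the same face, setting C1 and C5 syn to the C6 hydroxyl.

Step 18
Reactants: 24 epoxy ketone; 25 (R)-2-methylbutanoic acid
Product: 27 1β-[(S)-3-(TBDPS-oxy)butanoyl]-1α,6α-dihydroxy-10α-methyl-5β-[(R)-2-methylbutanoyloxy]-9β-(TIPS-oxy)-7α-[(TIPS)ethynyl]cycloheptane, via cesium (R)-2-methylbutanoate 26 (not isolated)
Conditions: 25 (5 equiv), Cs2CO3 (1.5 equiv), DMF, 60 °C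
Reagents that add atoms: none
Why: SN2 opening of the epoxide by a cesium carboxylate at the secondary C5 (the quaternary, carbonyl-flanked C1 is blocked), which inverts C5 to the 5β ester and leaves the 1α hydroxyl; the cis epoxy alcohol cannot undergo Payne rearrangement and the excess acid buffers the medium.

Step 19
Reactants: 27 silyl-protected ester
Product: 28 7α-ethynyl-1α,6α,9β-trihydroxy-1β-[(S)-3-hydroxybutanoyl]-10α-methyl-5β-[(R)-2-methylbutanoyloxy]cycloheptane
Conditions: Bu4NF, AcOH (1:1), THF, rt → 40 °C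
Reagents that add atoms: none
Why: Fluoride-induced cleavage of the two silyl ethers and of the alkynyl C–Si bond, buffered with acetic acid to suppress acyl migration, retro-aldol cleavage and β-elimination in the ketol chain.

Step 20
Reactants: 28 tetraol alkyne; 29 carbon monoxide
Product: 30 target CNP0291806.3
Conditions: PdCl2 (10 mol %), PPh3, SnCl2, CO (7 atm), MeCN, 75 °C
Reagents that add atoms: none
Why: Palladium-catalysed cyclocarbonylation of a homopropargylic alcohol, in which an alkoxycarbonyl complex of divalent palladium formed at the C6 oxygen adds syn across the alkyne and protonolysis releases the exo-methylene lactone; only the C6 hydroxyl is cis and adjacent to the ethynyl group, so the cis-fused five-membered lactone should form without change at any stereocentre.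

**Compound list**
1 | ethyl diazoacetate | CCOC(=O)C=[N+]=[N-] | starting material
2 | (tert-butyldimethylsilyloxy)acetaldehyde | O=CCO[Si](C)(C)C(C)(C)C | starting material
3 | ethyl 2-diazo-3-hydroxy-4-(tert-butyldimethylsilyloxy)butanoate (racemic) | CCOC(=O)C(=[N+]=[N-])C(O)CO[Si](C)(C)C(C)(C)C | intermediate
4 | ethyl (E)-2-diazo-4-(tert-butyldimethylsilyloxy)but-3-enoate (fragment 1) | CCOC(=O)C(=[N+]=[N-])/C=C/O[Si](C)(C)C(C)(C)C | intermediate
5 | diethyl (2-oxobutyl)phosphonate | CCC(=O)CP(=O)(OCC)OCC | starting material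
6 | 3-(triisopropylsilyl)prop-2-ynal | O=CC#C[Si](C(C)C)(C(C)C)C(C)C | starting material
7 | (E)-7-(triisopropylsilyl)hept-4-en-6-yn-3-one | CCC(=O)/C=C/C#C[Si](C(C)C)(C(C)C)C(C)C | intermediate
8 | (2Z,4E)-3-(triethylsilyloxy)-7-(triisopropylsilyl)hepta-2,4-dien-6-yne (fragment 2) | C/C=C(/C=C/C#C[Si](C(C)C)(C(C)C)C(C)C)O[Si](CC)(CC)CC | intermediate
9 | ethyl (1S,2R,3R)-1-[(E)-2-(tert-butyldimethylsilyloxy)ethenyl]-3-methyl-2-(triethylsilyloxy)-2-[(E)-4-(triisopropylsilyl)but-1-en-3-ynyl]cyclopropane-1-carboxylate (cis-divinylcyclopropane, not isolated) | CCOC(=O)[C@@]1(/C=C/O[Si](C)(C)C(C)(C)C)[C@@H](C)[C@@]1(/C=C/C#C[Si](C(C)C)(C(C)C)C(C)C)O[Si](CC)(CC)CC | intermediate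
10 | ethyl (6S,7S,10R)-6α-(TBS-oxy)-10α-methyl-9-(TES-oxy)-7α-[(TIPS)ethynyl]cyclohepta-1(5),8-diene-1-carboxylate | CC(C)(C)[Si](C)(C)O[C@@H]1[C@H](C#C[Si](C(C)C)(C(C)C)C(C)C)C=C(O[Si](CC)(CC)CC)[C@H](C)C(C(=O)OCC)=C1 | intermediate
11 | ethyl 6α-(TBS-oxy)-10α-methyl-9-oxo-7α-[(TIPS)ethynyl]cyclohept-1(5)-ene-1-carboxylate | CC(C)(C)[Si](C)(C)O[C@@H]1[C@H](C#C[Si](C(C)C)(C(C)C)C(C)C)CC(=O)[C@H](C)C(C(=O)OCC)=C1 | intermediate
12 | ethyl 6α-(TBS-oxy)-9α-hydroxy-10α-methyl-7α-[(TIPS)ethynyl]cyclohept-1(5)-ene-1-carboxylate | CC(C)(C)[Si](C)(C)O[C@@H]1[C@H](C#C[Si](C(C)C)(C(C)C)C(C)C)C[C@H](O)[C@H](C)C(C(=O)OCC)=C1 | intermediate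
13 | ethyl 6α-(TBS-oxy)-10α-methyl-9β-(4-nitrobenzoyloxy)-7α-[(TIPS)ethynyl]cyclohept-1(5)-ene-1-carboxylate | CC(C)(C)[Si](C)(C)O[C@@H]1[C@H](C#C[Si](C(C)C)(C(C)C)C(C)C)C[C@@H](OC(=O)c2ccc([N+](=O)[O-])cc2)[C@H](C)C(C(=O)OCC)=C1 | intermediate
14 | ethyl 6α-(TBS-oxy)-9β-hydroxy-10α-methyl-7α-[(TIPS)ethynyl]cyclohept-1(5)-ene-1-carboxylate | CC(C)(C)[Si](C)(C)O[C@@H]1[C@H](C#C[Si](C(C)C)(C(C)C)C(C)C)C[C@@H](O)[C@H](C)C(C(=O)OCC)=C1 | intermediate
15 | ethyl 6α-(TBS-oxy)-10α-methyl-9β-(TIPS-oxy)-7α-[(TIPS)ethynyl]cyclohept-1(5)-ene-1-carboxylate | CC(C)(C)[Si](C)(C)O[C@@H]1[C@H](C#C[Si](C(C)C)(C(C)C)C(C)C)C[C@@H](O[Si](C(C)C)(C(C)C)C(C)C)[C@H](C)C(C(=O)OCC)=C1 | intermediate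
16 | (S)-propylene oxide | C[C@H]1CO1 | starting material
17 | (S)-1-(phenylsulfonyl)propan-2-ol | C[C@H](O)CS(=O)(=O)c1ccccc1 | intermediate
18 | (S)-2-(tert-butyldiphenylsilyloxy)propyl phenyl sulfone (fragment 3) | C[C@H](O[Si](c1ccccc1)(c1ccccc1)C(C)(C)C)CS(=O)(=O)c1ccccc1 | intermediate
19 | N-methoxy-N-methyl-6α-(TBS-oxy)-10α-methyl-9β-(TIPS-oxy)-7α-[(TIPS)ethynyl]cyclohept-1(5)-ene-1-carboxamide | CC(C)(C)[Si](C)(C)O[C@@H]1[C@H](C#C[Si](C(C)C)(C(C)C)C(C)C)C[C@@H](O[Si](C(C)C)(C(C)C)C(C)C)[C@H](C)C(C(=O)N(C)OC)=C1 | intermediate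
20 | [(2S)-2-(tert-butyldiphenylsilyloxy)-1-(phenylsulfonyl)propyl]lithium (lithiated sulfone, not isolated) | C[C@H](O[Si](c1ccccc1)(c1ccccc1)C(C)(C)C)C([Li])S(=O)(=O)c1ccccc1 | intermediate
21 | 1-[(3S)-3-(TBDPS-oxy)-2-(phenylsulfonyl)butanoyl]-6α-(TBS-oxy)-10α-methyl-9β-(TIPS-oxy)-7α-[(TIPS)ethynyl]cyclohept-1(5)-ene (C3 epimers) | CC(C)(C)[Si](C)(C)O[C@@H]1[C@H](C#C[Si](C(C)C)(C(C)C)C(C)C)C[C@@H](O[Si](C(C)C)(C(C)C)C(C)C)[C@H](C)C(C(=O)C([C@H](C)O[Si](c2ccccc2)(c2ccccc2)C(C)(C)C)S(=O)(=O)c2ccccc2)=C1 | intermediate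
22 | 1-[(S)-3-(TBDPS-oxy)butanoyl]-6α-(TBS-oxy)-10α-methyl-9β-(TIPS-oxy)-7α-[(TIPS)ethynyl]cyclohept-1(5)-ene | CC(C)(C)[Si](C)(C)O[C@@H]1[C@H](C#C[Si](C(C)C)(C(C)C)C(C)C)C[C@@H](O[Si](C(C)C)(C(C)C)C(C)C)[C@H](C)C(C(=O)C[C@H](C)O[Si](c2ccccc2)(c2ccccc2)C(C)(C)C)=C1 | intermediate
23 | 1-[(S)-3-(TBDPS-oxy)butanoyl]-6α-hydroxy-10α-methyl-9β-(TIPS-oxy)-7α-[(TIPS)ethynyl]cyclohept-1(5)-ene | O[C@@H]1[C@H](C#C[Si](C(C)C)(C(C)C)C(C)C)C[C@@H](O[Si](C(C)C)(C(C)C)C(C)C)[C@H](C)C(C(=O)C[C@H](C)O[Si](c2ccccc2)(c2ccccc2)C(C)(C)C)=C1 | intermediate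
24 | 1α,5α-epoxy-1β-[(S)-3-(TBDPS-oxy)butanoyl]-6α-hydroxy-10α-methyl-9β-(TIPS-oxy)-7α-[(TIPS)ethynyl]cycloheptane | O[C@@H]1[C@H](C#C[Si](C(C)C)(C(C)C)C(C)C)C[C@@H](O[Si](C(C)C)(C(C)C)C(C)C)[C@H](C)[C@]2(C(=O)C[C@H](C)O[Si](c3ccccc3)(c3ccccc3)C(C)(C)C)O[C@H]12 | intermediate
25 | (R)-2-methylbutanoic acid | CC[C@@H](C)C(=O)O | starting material
26 | cesium (R)-2-methylbutanoate (not isolated) | CC[C@@H](C)C(=O)[O-].[Cs+] | intermediate
27 | 1β-[(S)-3-(TBDPS-oxy)butanoyl]-1α,6α-dihydroxy-10α-methyl-5β-[(R)-2-methylbutanoyloxy]-9β-(TIPS-oxy)-7α-[(TIPS)ethynyl]cycloheptane | O[C@@H]1[C@H](C#C[Si](C(C)C)(C(C)C)C(C)C)C[C@@H](O[Si](C(C)C)(C(C)C)C(C)C)[C@H](C)[C@@](O)(C(=O)C[C@H](C)O[Si](c2ccccc2)(c2ccccc2)C(C)(C)C)[C@H]1OC(=O)[C@H](C)CC | intermediate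
28 | 7α-ethynyl-1α,6α,9β-trihydroxy-1β-[(S)-3-hydroxybutanoyl]-10α-methyl-5β-[(R)-2-methylbutanoyloxy]cycloheptane | O[C@@H]1[C@H](C#C)C[C@@H](O)[C@H](C)[C@@](O)(C(=O)C[C@H](C)O)[C@H]1OC(=O)[C@H](C)CC | intermediate
29 | carbon monoxide | [C-]#[O+] | starting material
30 | CNP0291806.3, (1S,5S,6R,7S,9R,10S)-configured cis-fused α-methylene-γ-butyrolactone with 1α,9β-dihydroxy, 1β-[(S)-3-hydroxybutanoyl], 10α-methyl and 5β-[(R)-2-methylbutanoyloxy] groups | C=C1C(=O)O[C@@H]2[C@H]1C[C@@H](O)[C@H](C)[C@@](O)(C(=O)C[C@H](C)O)[C@H]2OC(=O)[C@H](C)CC | target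

**Step count**
Total: 20 steps. Longest linear sequence: 16 steps (steps 1, 2, 5–10, 13–20 from ethyl diazoacetate; the branch through steps 3 and 4 is equally long).

**Three steps most likely to fail**

Step 5. The bulky carbenoid may react too slowly with the trisubstituted enol ether, so that carbenoid dimerisation or cyclisation of 4 to a pyrazole takes over. Addition may also turn stepwise and zwitterionic, leading to five-membered-ring annulation or loss of the cis-divinyl relationship, and face selection may be weak. The fallback sets out from 8, 1 and 2 and returns at 10, assembling the same cyclopropane stepwise by known siloxycyclopropane chemistry. Copper-catalysed cyclopropanation of 8 with the small acceptor carbenoid from ethyl diazoacetate 1 (CuOTf, a monovalent copper salt, with a C2-symmetric bis(oxazoline) ligand, CH2Cl2) should give ethyl 3-methyl-2-(triethylsilyloxy)-2-[(E)-4-(triisopropylsilyl)but-1-en-3-ynyl]cyclopropane-1-carboxylate F1, with methyl cis to silyloxy by stereospecific addition and the ester epimers of no consequence. Deprotonation with LiN(iPr)2 at −78 °C and aldol addition of the cyclopropyl ester enolate to aldehyde 2, expected to enter anti to the silyloxy and methyl groups and therefore cis to the dienyl arm, should give the β-hydroxy ester F2. Dehydration with the Burgess reagent in warm toluene should give the E enol ether, which is cyclopropane 9 and should rearrange under the same conditions to 10.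

Step 18. The carboxylate may be too weak a nucleophile for the hindered secondary epoxide carbon, and prolonged heating with base may cause β-elimination of the silyloxy group in the ketol chain or migration of the new acyl group from O5 to O6. The fallback sets out from 24 and returns at 28. Acid-catalysed hydrolysis of the epoxy ketone (HClO4, THF/H2O, 0 °C), with water entering at C5 with inversion, should give the 1α,5β,6α-triol F3. The cis-disposed 1α and 6α hydroxyls would be bridged as the di-tert-butylsilylene F4 (tBu2Si(OTf)2, 2,6-lutidine), which leaves only the 5β hydroxyl free. Steglich esterification with acid 25 (EDC, DMAP, CH2Cl2) should give the 5β-(R)-2-methylbutanoate F5, and the buffered fluoride treatment of step 19 would remove the silylene together with the other silyl groups to give 28.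

Step 20. At 75 °C with SnCl2 the polyol may undergo palladium-induced cycloisomerisation of the alkynol to an enol ether, dehydration of the ketol chain or acyl migration before the lactone closes. The fallback sets out from 28 and returns at 30. Markovnikov hydrostannation of the terminal alkyne (Bu3SnH, Mo(CO)3(CNtBu)3, THF, 55 °C) should give the 1-(tributylstannyl)vinyl tetraol F6. Iododestannylation (I2, CH2Cl2, 0 °C) should give the 1-iodovinyl tetraol F7. Carbonylative lactonisation of this hydroxy vinyl iodide under mild conditions (Pd(PPh3)4, a zerovalent palladium complex, CO 1 atm, Et3N, THF, 40 °C) should close the same α-methylene lactone to give 30.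

**Further compounds**
F1 | step 5 | ethyl 3-methyl-2-(triethylsilyloxy)-2-[(E)-4-(triisopropylsilyl)but-1-en-3-ynyl]cyclopropane-1-carboxylate (ester epimers) | CCOC(=O)C1[C@@H](C)[C@@]1(/C=C/C#C[Si](C(C)C)(C(C)C)C(C)C)O[Si](CC)(CC)CC
F2 | step 5 | ethyl 1-[2-(tert-butyldimethylsilyloxy)-1-hydroxyethyl]-3-methyl-2-(triethylsilyloxy)-2-[(E)-4-(triisopropylsilyl)but-1-en-3-ynyl]cyclopropane-1-carboxylate (carbinol epimers) | CCOC(=O)[C@@]1(C(O)CO[Si](C)(C)C(C)(C)C)[C@@H](C)[C@@]1(/C=C/C#C[Si](C(C)C)(C(C)C)C(C)C)O[Si](CC)(CC)CC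
F3 | step 18 | 1β-[(S)-3-(TBDPS-oxy)butanoyl]-1α,5β,6α-trihydroxy-10α-methyl-9β-(TIPS-oxy)-7α-[(TIPS)ethynyl]cycloheptane | O[C@@H]1[C@H](C#C[Si](C(C)C)(C(C)C)C(C)C)C[C@@H](O[Si](C(C)C)(C(C)C)C(C)C)[C@H](C)[C@@](O)(C(=O)C[C@H](C)O[Si](c2ccccc2)(c2ccccc2)C(C)(C)C)[C@H]1O
F4 | step 18 | 1α,6α-O-(di-tert-butylsilylene) derivative of F3 with free 5β-hydroxyl | O1[C@@H]2[C@H](C#C[Si](C(C)C)(C(C)C)C(C)C)C[C@@H](O[Si](C(C)C)(C(C)C)C(C)C)[C@H](C)[C@@](O[Si]1(C(C)(C)C)C(C)(C)C)(C(=O)C[C@H](C)O[Si](c3ccccc3)(c3ccccc3)C(C)(C)C)[C@H]2O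
F5 | step 18 | 5β-[(R)-2-methylbutanoate] of F4 | O1[C@@H]2[C@H](C#C[Si](C(C)C)(C(C)C)C(C)C)C[C@@H](O[Si](C(C)C)(C(C)C)C(C)C)[C@H](C)[C@@](O[Si]1(C(C)(C)C)C(C)(C)C)(C(=O)C[C@H](C)O[Si](c3ccccc3)(c3ccccc3)C(C)(C)C)[C@H]2OC(=O)[C@H](C)CC
F6 | step 20 | 7α-[1-(tributylstannyl)ethenyl] analogue of 28 | O[C@@H]1[C@H](C(=C)[Sn](CCCC)(CCCC)CCCC)C[C@@H](O)[C@H](C)[C@@](O)(C(=O)C[C@H](C)O)[C@H]1OC(=O)[C@H](C)CC
F7 | step 20 | 7α-(1-iodoethenyl) analogue of 28 | O[C@@H]1[C@H](C(=C)I)C[C@@H](O)[C@H](C)[C@@](O)(C(=O)C[C@H](C)O)[C@H]1OC(=O)[C@H](C)CC
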